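The data were computed from invented constants; noise was put on by code.

Target plus over-reaction product is the sum I hold on to, since turning one into the other leaves it unchanged and new target raises it. Second substrate is the limiting reagent at 0.90 equiv. If the protic impurity takes it one for one, 5.00% of the charge goes there, and the ceiling of the sum is 85.0%. The noon run reads 84.9% at 20.0 min, close to that ceiling.

| setting | noon | dawn | midnight | autumn | cedar | ash | alder |
|---|---|---|---|---|---|---|---|
| starting material | 0.050 M | 0.050 M | 0.050 M | 0.025 M | 0.050 M (fed, over 25 min) | 0.050 M | 0.050 M |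
| second substrate | 0.90 equiv | 0.90 equiv | 0.90 equiv | 0.90 equiv | 0.900 equiv | 0.900 equiv | 0.900 equiv (fed, over 25 min) |
| protic impurity | 2.5 mM | 2.5 mM | 2.5 mM | 2.5 mM | 2.50 mM | 2.50 mM | 2.50 mM |
| enzyme | 0.029 mol% | 0.029 mol% | 0.029 mol% | 0.029 mol% | 0.029 mol% | 0.029 mol% | 0.029 mol% |
| added ligand | 56 µM | 78 µM | 120 µM | 56 µM | 56 µM | 56 µM | 56 µM |
| remark | run made earlier | run made earlier | run made earlier | run made earlier | all else is in the flask from the start; the feed brings no volume worth counting | everything together at the start | all else is in the flask from the start; the feed brings no volume worth counting |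
| time |  |  |  |  | 30 min | 30 min | 30 min |

| run | time / min | over-reaction product / % | target / % |
|---|---|---|---|
| noon | 2.50 | 6.6 | 28.1 |
| noon | 5.00 | 22.0 | 36.6 |
| noon | 8.00 | 37.9 | 34.1 |
| noon | 10.0 | 48.9 | 28.0 |
| noon | 12.0 | 55.9 | 19.0 |
| noon | 15.0 | 66.7 | 14.7 |
| noon | 20.0 | 75.9 | 9.0 |
| dawn | 1.00 | 1.9 | 12.9 |
| dawn | 3.00 | 9.5 | 29.6 |
| dawn | 5.00 | 21.0 | 35.6 |
| dawn | 8.00 | 37.9 | 33.7 |
| dawn | 10.0 | 46.8 | 27.0 |
| dawn | 15.0 | 66.0 | 14.1 |
| dawn | 20.0 | 75.3 | 8.6 |
| midnight | 1.33 | 2.5 | 17.3 |
| midnight | 2.00 | 3.2 | 22.3 |
| midnight | 3.00 | 6.2 | 29.0 |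
| midnight | 5.00 | 19.0 | 34.6 |
| midnight | 8.00 | 35.2 | 33.5 |
| midnight | 12.0 | 53.7 | 22.4 |
| midnight | 20.0 | 72.5 | 8.5 |
| autumn | 4.00 | 8.1 | 23.0 |
| autumn | 8.00 | 26.0 | 24.7 |
| autumn | 10.0 | 34.2 | 25.7 |
| autumn | 15.0 | 48.9 | 17.0 |
| autumn | 20.0 | 57.9 | 10.4 |

(readings scatter by 1 percentage point)

- what was read earlier has a scatter of 1 percentage point, one standard deviation

- the flask with the highest amount of over-reaction product, in percent of the starting material charged ("all alike" if they lie within 1.5 percentage points) (cedar / ash / alder / all alike)
- final over-reaction product, as a percentage of the starting material charged, in cedar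
- final over-reaction product, as a percentage of the starting material charged, in ash
- final over-reaction product, as a percentage of the starting material charged, in alder

Ash has the charges of noon, so the two differ in time: noon was last read at 20.0 min, with 9.0% still target, and ash runs to 30 min. What matters now is how fast target leaves. I divide the rise of over-reaction product per minute by the mean [target] over the same span, so that the clock drops out, and call the result the hand-over constant 0.167 min⁻¹, a first-order rate constant read from noon between 10.0 min and 15.0 min, with the scatter of those readings. Over the extra minutes I take the sum as full, so noon's target shrinks to 1.70%, and ash ends near 83.3%.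

Cedar and alder are another matter. I let formation follow the feed, at 0.0340 min⁻¹ of the charge. Dividing that rate by the hand-over constant gives a standing target of 20.4%. This decays for the 5.00 min after the feed stops, which puts both flasks near 76.1%, less than ash.

The forecast also ranks ash first, with 83% (80% to 87%), and says “both feeds limit formation”, but it gives cedar 69% and alder 69%, below my figure.

The flasks give 83.0% in ash, 72.5% in cedar and 67.7% in alder, so ash stands highest.

    starting material + enzyme ⇌ starting complex (K = 56.0 M⁻¹, k = 32800 M⁻¹ s⁻¹)
    second substrate + starting complex ⇌ ternary complex (K = 90.0 M⁻¹, k = 1.14 × 10⁵ M⁻¹ s⁻¹)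
    ternary complex → enzyme + target (k = 13.2 s⁻¹)
    enzyme + added ligand ⇌ idle complex, settled at all times (K = 18000 M⁻¹)
    target → over-reaction product (k = 0.00274 s⁻¹)
    second substrate + protic impurity → quenched reagent (k = 4.70 M⁻¹ s⁻¹)

Ash holds 1.84% target at 30.0 min, while both fed flasks fall below my reckoning. In cedar, target goes from 15.7% at the end of the feed to 9.96% at 30.0 min, and the hand-over constant times the mean of the two gives 11 percentage points over the last minutes, against a rise of over-reaction product of 11 points. Alder still holds 13.5% target at 30.0 min, with a half-life of 4.15 min by the same constant, and at 300 min its over-reaction product stands at 85.0%.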